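**Plan**

1. Retrosynthetic cuts, in order: the lactam N–C bonds (ammonia plus a macrocyclic keto thioester); the CH2–CH bond of the lactam, which is also a bond of the 13-membered ring (β-keto thioester plus chloromethyl ketone); ring C at two bonds at once, C-1–C-9a and the epoxide C-3–C-4 bond; the aryl ether C-9–O; ring A.
2. Enabling feature: in ring C (the epoxycyclohexane fused at C-4a/C-9a to cyclopentane ring B) C-1 and the epoxide CH C-3 both flank C-2. With C-2 temporarily a ketone they are the α- and γ-carbons of a γ-chloro-β-keto ester (a 1,3-bis-nucleophile). C-9a and C-4 are then the β-carbon and carbonyl carbon of a ring-B acetylcyclopentene (a 1,3-bis-electrophile), whose carbonyl oxygen becomes the epoxide oxygen.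
3. Forward order: ring B (chiral pool) → ring A (conjugate addition/alkylation, carbonyl-ene, HAT hydrogenation) → enone → aryl ether → ring C with its epoxide (Michael–Darzens annulation) → C-2 ketone converted to CH–CH3 → 13-membered ring by C-alkylation → hydroxy lactam.
4. Stereochemistry: C-9 from (R)-4-silyloxycyclopentenone (inverted in the Mitsunobu step); C-8a and C-4b by anti addition and trans alkylation; C-6 and C-8 by thermodynamic HAT hydrogenation; C-9a, C-4a, C-3 and C-4 in the key step; C-2 by directed hydrogenation; C-1 and the hemiaminal carbon by equilibration.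

Key step: step 14

Conventions: hydrindanes carry indene locants (C-7a bears the angular methyl); tricycles carry fluorene locants (C-1 ester or acyl, C-2, C-3/C-4 epoxide, C-4b angular methyl, C-9 aryloxy). β is the face of the angular methyl group. Ar = 4-[(S)-2-(tert-butyldimethylsilyloxy)-3-chloropropyl]phenyl. "Core" = 9β-OAr-3β,4β-epoxy-4α,4bβ,6α,8α-tetramethyl with 4aα-H, 8aα-H, 9aβ-H.

Remark: the hemiaminal carbon forms reversibly; it is assumed that the strained cyclophane admits only the natural configuration there.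

**Route**

Step 1
Reactants: 1 (R)-4-[(tert-butyldimethylsilyl)oxy]cyclopent-2-en-1-one
Product: 2 (R)-4-[(tert-butyldimethylsilyl)oxy]-2-iodocyclopent-2-en-1-one
Conditions: I2, pyridine, CH2Cl2, 0 °C → rt
Reagents that add atoms: iodine, II
Why: α-iodination of the enone by pyridine addition, iodination and elimination leaves the stereocentre untouched.

Step 2
Reactants: 2 (R)-4-[(tert-butyldimethylsilyl)oxy]-2-iodocyclopent-2-en-1-one
Product: 3 (R)-4-[(tert-butyldimethylsilyl)oxy]-2-methylcyclopent-2-en-1-one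
Conditions: Me4Sn, Pd2(dba)3 (2.5 mol%), AsPh3, CuI, NMP, 50 °C
Reagents that add atoms: tetramethylstannane, C[Sn](C)(C)C
Why: Stille coupling of an α-iodoenone under neutral conditions should spare the base-sensitive β-silyloxy ketone; no stereocentre is formed.

Step 3
Reactants: 3 (R)-4-[(tert-butyldimethylsilyl)oxy]-2-methylcyclopent-2-en-1-one
Product: 5 4-silyloxy-2-methyl-3-isopropenyl-2-propargylcyclopentanone (isopropenyl trans to both the silyloxy and the propargyl group), via magnesium enolate 4 (not isolated)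
Conditions: isopropenylMgBr, CuBr·SMe2 (20 mol%), THF, −78 °C; then HMPA, propargyl bromide, −78 → −20 °C
Reagents that add atoms: isopropenylmagnesium bromide, CC(=C)[Mg]Br; propargyl bromide, C#CCBr
Why: copper-catalysed 1,4-addition should enter anti to the silyloxy group and the regiodefined enolate should be alkylated trans to the new isopropenyl group (three-component coupling), which sets the quaternary carbon.

Step 4
Reactants: 5 the propargyl ketone
Product: 6 4-silyloxy-2-methyl-2-(2-oxopropyl)-3-isopropenylcyclopentanone (same configuration)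
Conditions: Ph3PAuNTf2 (2 mol%), dioxane–H2O, 60 °C
Reagents that add atoms: water, O
Why: gold(I)-catalysed Markovnikov hydration of the terminal alkyne should give the methyl ketone without touching a stereocentre.

Step 5
Reactants: 6 the diketone
Product: 7 3α-silyloxy-6-hydroxy-6,7aβ-dimethyl-4-methylidene-3aα-H-octahydroinden-1-one (trans-fused; C-6 carbinol configuration not controlled)
Conditions: Me2AlCl (2 equiv), CH2Cl2, −78 → 0 °C
Reagents that add atoms: none
Why: a type II intramolecular carbonyl-ene reaction should join the terminal alkene carbon to the side-chain ketone in a six-membered ring, with the trans fusion already fixed by the two trans side chains.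

Step 6
Reactants: 7 the tertiary alcohol
Product: 8 3α-silyloxy-6,7aβ-dimethyl-4-methylidene-3aα-H-2,3,3a,4,7,7a-hexahydroinden-1-one (5,6-ene, with double-bond isomers)
Conditions: Burgess reagent, toluene, 60 °C
Reagents that add atoms: none
Why: syn-elimination of the tertiary alcohol through its sulfamate; the position of the new alkene does not matter because all isomers converge in step 7.

Step 7
Reactants: 8 the diene (isomer mixture)
Product: 9 3α-silyloxy-4α,6α,7aβ-trimethyl-3aα-H-octahydroinden-1-one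
Conditions: Mn(dpm)3 (10 mol%), PhSiH3, t-BuOOH, i-PrOH, rt
Reagents that add atoms: none
Why: hydrogen-atom-transfer hydrogenation goes through tertiary ring radicals that should take up hydrogen axially, so both new methyl groups should end up equatorial (4α,6α) in the presence of the ketone.

Step 8
Reactants: 9 the hydrindanone
Product: 10 3α-silyloxy-4α,6α,7aβ-trimethyl-3a,4,5,6,7,7a-hexahydro-3H-inden-1-yl triflate
Conditions: KHMDS, PhNTf2, THF, −78 °C
Reagents that add atoms: N-phenyl-bis(trifluoromethanesulfonimide), O=S(=O)(N(c1ccccc1)S(=O)(=O)C(F)(F)F)C(F)(F)F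
Why: kinetic deprotonation can occur only at C-2 because C-7a is quaternary, and cold trapping as the enol triflate should precede β-elimination of the silyloxy group.

Step 9
Reactants: 10 the enol triflate
Product: 12 1-(3α-hydroxy-4α,6α,7aβ-trimethyl-3aα-H-3a,4,5,6,7,7a-hexahydro-3H-inden-1-yl)ethanone, via ethoxydiene 11 (not isolated)
Conditions: tributyl(1-ethoxyvinyl)stannane, Pd(PPh3)4 (5 mol%), LiCl, THF, 65 °C; then 2 M HCl, THF, rt
Reagents that add atoms: tributyl(1-ethoxyvinyl)stannane, CCOC(=C)[Sn](CCCC)(CCCC)CCCC; water, O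
Why: Stille coupling with an acetyl-anion equivalent, then acid hydrolysis of the enol ether and of the silyl ether, is the standard route from a hindered cyclopentanone to a 1-acetylcyclopentene.

Step 10
Reactants: 13 1-(benzyloxy)-4-bromobenzene; 14 (S)-epichlorohydrin
Product: 16 (S)-1-[4-(benzyloxy)phenyl]-3-chloropropan-2-ol, via Grignard reagent 15 (not isolated)
Conditions: Mg, THF, rt; then CuI (10 mol%), 14, −40 → 0 °C; H2O
Reagents that add atoms: none
Why: copper-catalysed opening of the epoxide at its unsubstituted carbon by the aryl Grignard reagent does not touch the stereocentre, which is oxidised away later.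

Step 11
Reactants: 16 the chlorohydrin
Product: 17 its tert-butyldimethylsilyl ether
Conditions: TBSCl, imidazole, DMF, rt
Reagents that add atoms: tert-butyldimethylsilyl chloride, CC(C)(C)[Si](C)(C)Cl
Why: silylation masks the secondary alcohol so that only the phenol takes part in the Mitsunobu step and the chlorohydrin cannot close to an epoxide.

Step 12
Reactants: 17 the benzyl ether
Product: 18 4-[(S)-2-(tert-butyldimethylsilyloxy)-3-chloropropyl]phenol
Conditions: H2 (1 atm), 10% Pd/C, EtOAc, rt
Reagents that add atoms: none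
Why: hydrogenolysis of the benzyl ether should leave the alkyl chloride and the silyl ether intact.

Step 13
Reactants: 12 the 3α-hydroxy enone; 18 the phenol
Product: 19 1-(3β-OAr-4α,6α,7aβ-trimethyl-3aα-H-3a,4,5,6,7,7a-hexahydro-3H-inden-1-yl)ethanone
Conditions: PPh3, DIAD, toluene, 0 °C → rt
Reagents that add atoms: none
Why: Mitsunobu etherification (SN2 with inversion; SN2′ would have to attack the acyl-bearing alkene carbon) should turn the 3α-alcohol into the 3β-aryl ether, cis to the angular methyl as in the target.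

Step 14
Reactants: 19 the aryloxy enone; 20 methyl 4-chloro-3-oxobutanoate
Product: 23 methyl 2-(triflyloxy)-core-3,4,4a,4b,5,6,7,8,8a,9,9a-undecahydrofluorene-1-carboxylate (1,2-ene), via Michael adduct 21 (not isolated), via epoxy keto ester 22 (not isolated)
Conditions: Cs2CO3 (2.5 equiv), MeCN, 0 °C → rt; then PhNTf2, rt
Reagents that add atoms: N-phenyl-bis(trifluoromethanesulfonimide), O=S(=O)(N(c1ccccc1)S(=O)(=O)C(F)(F)F)C(F)(F)F
Why: Proposed new method: the caesium enolate of 20 adds through its doubly activated carbon to the β-carbon of the acetylcyclopentene (Michael addition, C-1–C-9a) and proton transfer restores the stabilised keto ester enolate and the methyl ketone; the γ-chloro carbon then adds reversibly to that ketone (intramolecular aldol, 6-(enolendo)-exo-trig, ring C, C-3–C-4), the tertiary alkoxide displaces chloride (3-exo-tet, epoxide), and the enolate of 22 is O-triflated in the same flask. The closest known reaction types are the amine-catalysed Michael/aldol/SN2 epoxy-annulation of γ-chloro-β-keto esters with enals, the Robinson-type annulation of acetoacetates with enones, and the Darzens reaction; a ketone as aldol acceptor under carbonate is the unproven part. C-9a should be set by attack on the α face, anti to both the angular methyl and the 9β-aryloxy group, as in conjugate additions to 16-en-20-oxo steroids; C-4a is epimerisable and should settle with the acetyl group β, trans to the new substituent, which is the arrangement that closes to the trans-fused ring. C-3 and C-4 are fixed stereoelectronically: only the aldolate with axial 4β-O and axial 3α-Cl is antiperiplanar for closure, so other aldolates revert and the mixture funnels into the 3β,4β-epoxide with the 4-methyl equatorial. The step needs aldol/epoxide closure to beat O-alkylation to a furanone and Favorskii-type loss of chloride; the six-membered aldol, the irreversible epoxide closure and keeping the keto ester as its enolate (which masks its own carbonyls) are what should secure this.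

Step 15
Reactants: 23 the enol triflate
Product: 24 methyl 2-methyl-core-undecahydrofluorene-1-carboxylate (1,2-ene)
Conditions: MeMgBr, Fe(acac)3 (5 mol%), THF–NMP, −30 °C
Reagents that add atoms: methylmagnesium bromide, C[Mg]Br
Why: iron-catalysed cross-coupling of a β-keto ester enol triflate with a methyl Grignard reagent should be faster than addition to the ester or the epoxide; no stereocentre is formed.

Step 16
Reactants: 24 the conjugated ester
Product: 25 methyl 2-methylidene-core-dodecahydrofluorene-1-carboxylate (C-1 epimers)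
Conditions: LDA, THF–DMPU, −78 °C; then AcOH, −78 °C
Reagents that add atoms: none
Why: γ-deprotonation of the new methyl group gives the extended enolate, and kinetic α-protonation (deconjugation) should move the alkene to the exocyclic position.

Step 17
Reactants: 25 the methylidene ester
Product: 26 methyl 2α-methyl-core-dodecahydrofluorene-1-carboxylate (C-1 epimers)
Conditions: H2 (1 atm), [Ir(cod)(PCy3)(py)]PF6 (5 mol%), CH2Cl2, 0 °C → rt
Reagents that add atoms: none
Why: in this directed hydrogenation the iridium should bind the β-face epoxide oxygen and the neighbouring ester carbonyl and deliver hydrogen to the β face of the 1,1-disubstituted alkene, so the C-2 methyl becomes α (equatorial).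

Step 18
Reactants: 26 the saturated ester
Product: 27 2α-methyl-core-dodecahydrofluorene-1β-carboxylic acid
Conditions: NaOMe (0.3 equiv), MeOH, 40 °C; then LiOH, THF–H2O, rt; aq. NaH2PO4
Reagents that add atoms: lithium hydroxide, [Li+].[OH-]
Why: methoxide should equilibrate C-1 to the all-equatorial 1β-ester, trans to the 2α-methyl, before saponification fixes it as the carboxylate.

Step 19
Reactants: 27 the acid
Product: 29 S-tert-butyl 3-oxo-3-(2α-methyl-core-dodecahydrofluoren-1β-yl)propanethioate, via acyl imidazole 28 (not isolated)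
Conditions: CDI, THF, rt; then LiCH2C(O)S-t-Bu (2.2 equiv, from S-tert-butyl thioacetate and LiHMDS), THF, −78 °C; aq. NH4Cl
Reagents that add atoms: S-tert-butyl thioacetate, CC(=O)SC(C)(C)C
Why: crossed Claisen acylation of the thioacetate enolate by the acyl imidazole gives the β-keto thioester, which the second equivalent of enolate deprotonates and so protects from further attack.

Step 20
Reactants: 29 the silyl-protected keto thioester
Product: 30 the chlorohydrin (Ar side chain now (S)-CH2CH(OH)CH2Cl)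
Conditions: TBAF, AcOH, THF, 0 °C → rt
Reagents that add atoms: none
Why: acetic-acid-buffered fluoride should remove the silyl group without letting the alkoxide close the chlorohydrin to an epoxide.

Step 21
Reactants: 30 the chlorohydrin
Product: 31 the chloromethyl ketone (Ar side chain now CH2C(=O)CH2Cl)
Conditions: Dess–Martin periodinane, NaHCO3, CH2Cl2, 0 °C
Reagents that add atoms: none
Why: buffered Dess–Martin oxidation of the secondary alcohol should spare the epoxide and the β-keto thioester.

Step 22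
Reactants: 31 the chloromethyl ketone
Product: 32 the 13-membered cyclophane keto thioester (S-tert-butyl ester at the new CH, flanked by the C-1 ketone and the CH2C(=O)CH2Ar unit)
Conditions: Cs2CO3, NaI (10 mol%), MeCN (0.5 mM, slow addition), rt
Reagents that add atoms: none
Why: intramolecular C-alkylation of the soft caesium enolate of the β-keto thioester by the α-chloro ketone should close the cyclophane at its most flexible sp3–sp3 bond under high dilution.

Step 23
Reactants: 32 the macrocyclic keto thioester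
Product: 34 pyrrospirone O, via keto amide 33 (not isolated)
Conditions: NH3 (0.5 M in dioxane), AgO2CCF3, THF, 0 °C → rt
Reagents that add atoms: ammonia, N
Why: silver-promoted aminolysis of the thioester gives the primary β-keto amide, whose nitrogen should add to the benzylic ketone (5-exo-trig) to give the hydroxy lactam, with the hemiaminal carbon equilibrating and the β-dicarbonyl enolising.

**Compound list**

1 | (R)-4-[(tert-butyldimethylsilyl)oxy]cyclopent-2-en-1-one | O=C1C=C[C@H](O[Si](C)(C)C(C)(C)C)C1 | starting material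
2 | (R)-4-[(tert-butyldimethylsilyl)oxy]-2-iodocyclopent-2-en-1-one | O=C1C(I)=C[C@H](O[Si](C)(C)C(C)(C)C)C1 | intermediate
3 | (R)-4-[(tert-butyldimethylsilyl)oxy]-2-methylcyclopent-2-en-1-one | O=C1C(C)=C[C@H](O[Si](C)(C)C(C)(C)C)C1 | intermediate
4 | bromomagnesium enolate of 3-isopropenyl-2-methyl-4-silyloxycyclopentanone (isopropenyl trans to silyloxy) | CC1=C(O[Mg]Br)C[C@@H](O[Si](C)(C)C(C)(C)C)[C@@H]1C(C)=C | intermediate (not isolated)
5 | 4-silyloxy-2-methyl-3-isopropenyl-2-propargylcyclopentanone (isopropenyl trans to silyloxy and to propargyl) | O=C1C[C@@H](O[Si](C)(C)C(C)(C)C)[C@H](C(C)=C)[C@@]1(C)CC#C | intermediate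
6 | 4-silyloxy-2-methyl-2-(2-oxopropyl)-3-isopropenylcyclopentanone | O=C1C[C@@H](O[Si](C)(C)C(C)(C)C)[C@H](C(C)=C)[C@@]1(C)CC(C)=O | intermediate
7 | 3α-silyloxy-6-hydroxy-6,7aβ-dimethyl-4-methylidene-3aα-H-octahydroinden-1-one (C-6 not controlled) | O=C1C[C@@H](O[Si](C)(C)C(C)(C)C)[C@@H]2C(=C)CC(C)(O)C[C@@]12C | intermediate
8 | 3α-silyloxy-6,7aβ-dimethyl-4-methylidene-3aα-H-hexahydroinden-1-one (5,6-ene, with isomers) | O=C1C[C@@H](O[Si](C)(C)C(C)(C)C)[C@@H]2C(=C)C=C(C)C[C@@]12C | intermediate
9 | 3α-silyloxy-4α,6α,7aβ-trimethyl-3aα-H-octahydroinden-1-one | O=C1C[C@@H](O[Si](C)(C)C(C)(C)C)[C@@H]2[C@@H](C)C[C@@H](C)C[C@@]12C | intermediate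
10 | 3α-silyloxy-4α,6α,7aβ-trimethyl-hexahydro-3H-inden-1-yl triflate | O=S(=O)(OC1=C[C@@H](O[Si](C)(C)C(C)(C)C)[C@@H]2[C@@H](C)C[C@@H](C)C[C@@]12C)C(F)(F)F | intermediate
11 | 1-(1-ethoxyvinyl)-3α-silyloxy-4α,6α,7aβ-trimethyl-hexahydro-3H-indene | CCOC(=C)C1=C[C@@H](O[Si](C)(C)C(C)(C)C)[C@@H]2[C@@H](C)C[C@@H](C)C[C@@]12C | intermediate (not isolated)
12 | 1-(3α-hydroxy-4α,6α,7aβ-trimethyl-3aα-H-hexahydro-3H-inden-1-yl)ethanone | CC(=O)C1=C[C@@H](O)[C@@H]2[C@@H](C)C[C@@H](C)C[C@@]12C | intermediate
13 | 1-(benzyloxy)-4-bromobenzene | Brc1ccc(OCc2ccccc2)cc1 | starting material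
14 | (S)-epichlorohydrin | ClC[C@@H]1CO1 | starting material
15 | [4-(benzyloxy)phenyl]magnesium bromide | Br[Mg]c1ccc(OCc2ccccc2)cc1 | intermediate (not isolated)
16 | (S)-1-[4-(benzyloxy)phenyl]-3-chloropropan-2-ol | ClC[C@@H](O)Cc1ccc(OCc2ccccc2)cc1 | intermediate
17 | (S)-1-[4-(benzyloxy)phenyl]-3-chloropropan-2-yl tert-butyldimethylsilyl ether | ClC[C@@H](O[Si](C)(C)C(C)(C)C)Cc1ccc(OCc2ccccc2)cc1 | intermediate
18 | 4-[(S)-2-(tert-butyldimethylsilyloxy)-3-chloropropyl]phenol | ClC[C@@H](O[Si](C)(C)C(C)(C)C)Cc1ccc(O)cc1 | intermediate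
19 | 1-(3β-OAr-4α,6α,7aβ-trimethyl-3aα-H-hexahydro-3H-inden-1-yl)ethanone | CC(=O)C1=C[C@H](Oc3ccc(C[C@H](O[Si](C)(C)C(C)(C)C)CCl)cc3)[C@@H]2[C@@H](C)C[C@@H](C)C[C@@]12C | intermediate
20 | methyl 4-chloro-3-oxobutanoate | COC(=O)CC(=O)CCl | starting material
21 | methyl 4-chloro-2-(1β-acetyl-3β-OAr-4α,6α,7aβ-trimethyl-octahydroinden-2α-yl)-3-oxobutanoate | CC(=O)[C@@H]1[C@@H](C(C(=O)OC)C(=O)CCl)[C@H](Oc3ccc(C[C@H](O[Si](C)(C)C(C)(C)C)CCl)cc3)[C@@H]2[C@@H](C)C[C@@H](C)C[C@@]12C | intermediate (not isolated)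
22 | methyl 2-oxo-core-dodecahydrofluorene-1-carboxylate | COC(=O)C1C(=O)[C@H]2O[C@@]2(C)[C@@H]3[C@@H]1[C@H](Oc5ccc(C[C@H](O[Si](C)(C)C(C)(C)C)CCl)cc5)[C@@H]4[C@@H](C)C[C@@H](C)C[C@@]34C | intermediate (not isolated)
23 | methyl 2-(triflyloxy)-core-undecahydrofluorene-1-carboxylate (1,2-ene) | COC(=O)C1=C(OS(=O)(=O)C(F)(F)F)[C@H]2O[C@@]2(C)[C@@H]3[C@@H]1[C@H](Oc5ccc(C[C@H](O[Si](C)(C)C(C)(C)C)CCl)cc5)[C@@H]4[C@@H](C)C[C@@H](C)C[C@@]34C | intermediate
24 | methyl 2-methyl-core-undecahydrofluorene-1-carboxylate (1,2-ene) | COC(=O)C1=C(C)[C@H]2O[C@@]2(C)[C@@H]3[C@@H]1[C@H](Oc5ccc(C[C@H](O[Si](C)(C)C(C)(C)C)CCl)cc5)[C@@H]4[C@@H](C)C[C@@H](C)C[C@@]34C | intermediate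
25 | methyl 2-methylidene-core-dodecahydrofluorene-1-carboxylate (C-1 epimers) | COC(=O)C1C(=C)[C@H]2O[C@@]2(C)[C@@H]3[C@@H]1[C@H](Oc5ccc(C[C@H](O[Si](C)(C)C(C)(C)C)CCl)cc5)[C@@H]4[C@@H](C)C[C@@H](C)C[C@@]34C | intermediate
26 | methyl 2α-methyl-core-dodecahydrofluorene-1-carboxylate (C-1 epimers) | COC(=O)C1[C@H](C)[C@H]2O[C@@]2(C)[C@@H]3[C@@H]1[C@H](Oc5ccc(C[C@H](O[Si](C)(C)C(C)(C)C)CCl)cc5)[C@@H]4[C@@H](C)C[C@@H](C)C[C@@]34C | intermediate
27 | 2α-methyl-core-dodecahydrofluorene-1β-carboxylic acid | OC(=O)[C@H]1[C@H](C)[C@H]2O[C@@]2(C)[C@@H]3[C@@H]1[C@H](Oc5ccc(C[C@H](O[Si](C)(C)C(C)(C)C)CCl)cc5)[C@@H]4[C@@H](C)C[C@@H](C)C[C@@]34C | intermediate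
28 | acyl imidazole of 27 | O=C(n6ccnc6)[C@H]1[C@H](C)[C@H]2O[C@@]2(C)[C@@H]3[C@@H]1[C@H](Oc5ccc(C[C@H](O[Si](C)(C)C(C)(C)C)CCl)cc5)[C@@H]4[C@@H](C)C[C@@H](C)C[C@@]34C | intermediate (not isolated)
29 | S-tert-butyl 3-oxo-3-(2α-methyl-core-dodecahydrofluoren-1β-yl)propanethioate | CC(C)(C)SC(=O)CC(=O)[C@H]1[C@H](C)[C@H]2O[C@@]2(C)[C@@H]3[C@@H]1[C@H](Oc5ccc(C[C@H](O[Si](C)(C)C(C)(C)C)CCl)cc5)[C@@H]4[C@@H](C)C[C@@H](C)C[C@@]34C | intermediate
30 | chlorohydrin of 29 (side chain (S)-CH2CH(OH)CH2Cl) | CC(C)(C)SC(=O)CC(=O)[C@H]1[C@H](C)[C@H]2O[C@@]2(C)[C@@H]3[C@@H]1[C@H](Oc5ccc(C[C@H](O)CCl)cc5)[C@@H]4[C@@H](C)C[C@@H](C)C[C@@]34C | intermediate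
31 | chloromethyl ketone (side chain CH2C(=O)CH2Cl) | CC(C)(C)SC(=O)CC(=O)[C@H]1[C@H](C)[C@H]2O[C@@]2(C)[C@@H]3[C@@H]1[C@H](Oc5ccc(CC(=O)CCl)cc5)[C@@H]4[C@@H](C)C[C@@H](C)C[C@@]34C | intermediate
32 | 13-membered cyclophane 1,4-diketo S-tert-butyl thioester | C[C@@H]1C[C@H](C)[C@H]2[C@H]3Oc4ccc(cc4)CC(=O)CC(C(=O)SC(C)(C)C)C(=O)[C@H]5[C@H](C)[C@H]6O[C@@]6(C)[C@H]([C@H]35)[C@]2(C)C1 | intermediate
33 | cyclophane 1,4-diketo primary amide | C[C@@H]1C[C@H](C)[C@H]2[C@H]3Oc4ccc(cc4)CC(=O)CC(C(N)=O)C(=O)[C@H]5[C@H](C)[C@H]6O[C@@]6(C)[C@H]([C@H]35)[C@]2(C)C1 | intermediate (not isolated)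
34 | pyrrospirone O | C[C@@H]1C[C@H](C)[C@H]2[C@H]3Oc4ccc(cc4)C[C@]4(O)C/C(=C(/O)[C@H]5[C@H](C)[C@H]6O[C@@]6(C)[C@H]([C@H]35)[C@]2(C)C1)C(=O)N4 | target

**Step count and risks**

Total: 23 steps. Longest linear sequence: 20 steps (steps 1–9 and 13–23, from 1).

Most likely to fail:

1. Step 14 (proposed method). The aldol stage onto a hindered methyl ketone may be slower than O-alkylation of the keto ester enolate (furanone formation) or Favorskii-type loss of the γ-chloride, and the Michael addition to the hindered enone may be sluggish. The fallback makes the same two ring bonds by a Robinson-type annulation and adds the epoxide oxygen afterwards. It sets out from 19 and comes back at 24. Compound 19 and methyl acetoacetate (NaOMe, MeOH, reflux) should give by Michael addition and aldol condensation the cyclohexenone keto ester F1. Triflation (NaH, PhNTf2) gives the dienyl triflate F2, and iron-catalysed methylation gives the diene ester F3. Epoxidation of the remote, electron-richer C-3=C-4 bond (mCPBA, NaHCO3, CH2Cl2, 0 °C) then gives 24. The face of epoxidation is reagent-controlled here and would have to be established; the trans-diaxial control of the main route is lost.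

2. Step 22. Strain in the 13-membered cyclophane may divert the enolate into oligomerisation or O-alkylation. The fallback closes a less strained 14-membered sulfide first and contracts it. It sets out from 31 and comes back at 32. Chlorination of the keto thioester carbon (NCS) gives the dichloride F4, and Na2S under high dilution gives the cyclic sulfide F5. Oxidation (mCPBA) gives the sulfone F6. A Ramberg–Bäcklund reaction (KOH/Al2O3, CBr2F2, t-BuOH) through the α-bromo sulfone F7 gives the ene-dione F8, whose conjugate reduction (Zn, aq. NH4Cl, THF) gives 32.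

3. Step 17. Hydrogen may be delivered to the α face (giving the axial 2β-methyl), or the cationic iridium species may open the allylic epoxide. The fallback brings in the methyl group, not hydrogen, as the incoming group anti to the epoxide. It sets out from 22, isolated before triflation in step 14, and comes back at 26. Reduction (NaBH4, MeOH, −40 °C) gives the hydroxy ester F9, mesylation (MsCl, Et3N) gives the mesylate F10, and elimination with DBU gives the 1-ene ester F11. Copper-catalysed conjugate addition (MeMgBr, CuBr·SMe2, TMSCl, THF, −78 °C) should then add methyl to C-2 from the α face and give 26, with C-1 equilibrated in step 18. SN2′ opening of the vinyl epoxide is the competing process to watch.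

Further compounds
F1 | step 14 | methyl 9β-OAr-4,4bβ,6α,8α-tetramethyl-2-oxo-decahydrofluorene-1-carboxylate (3,4-ene, no epoxide) | COC(=O)C1C(=O)C=C(C)[C@@H]2[C@@H]1[C@H](Oc5ccc(C[C@H](O[Si](C)(C)C(C)(C)C)CCl)cc5)[C@@H]3[C@@H](C)C[C@@H](C)C[C@@]23C
F2 | step 14 | 2-triflyloxy-1,3-diene ester derived from F1 | COC(=O)C1=C(OS(=O)(=O)C(F)(F)F)C=C(C)[C@@H]2[C@@H]1[C@H](Oc5ccc(C[C@H](O[Si](C)(C)C(C)(C)C)CCl)cc5)[C@@H]3[C@@H](C)C[C@@H](C)C[C@@]23C
F3 | step 14 | methyl 9β-OAr-2,4,4bβ,6α,8α-pentamethyl-1,3-diene-1-carboxylate | COC(=O)C1=C(C)C=C(C)[C@@H]2[C@@H]1[C@H](Oc5ccc(C[C@H](O[Si](C)(C)C(C)(C)C)CCl)cc5)[C@@H]3[C@@H](C)C[C@@H](C)C[C@@]23C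
F4 | step 22 | α-chloro keto thioester of 31 (dichloride) | CC(C)(C)SC(=O)C(Cl)C(=O)[C@H]1[C@H](C)[C@H]2O[C@@]2(C)[C@@H]3[C@@H]1[C@H](Oc5ccc(CC(=O)CCl)cc5)[C@@H]4[C@@H](C)C[C@@H](C)C[C@@]34C
F5 | step 22 | 14-membered cyclic sulfide | C[C@@H]1C[C@H](C)[C@H]2[C@H]3Oc4ccc(cc4)CC(=O)CSC(C(=O)SC(C)(C)C)C(=O)[C@H]5[C@H](C)[C@H]6O[C@@]6(C)[C@H]([C@H]35)[C@]2(C)C1
F6 | step 22 | 14-membered cyclic sulfone | C[C@@H]1C[C@H](C)[C@H]2[C@H]3Oc4ccc(cc4)CC(=O)CS(=O)(=O)C(C(=O)SC(C)(C)C)C(=O)[C@H]5[C@H](C)[C@H]6O[C@@]6(C)[C@H]([C@H]35)[C@]2(C)C1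
F7 | step 22 | α-bromo sulfone (formed in situ) | C[C@@H]1C[C@H](C)[C@H]2[C@H]3Oc4ccc(cc4)CC(=O)CS(=O)(=O)C(Br)(C(=O)SC(C)(C)C)C(=O)[C@H]5[C@H](C)[C@H]6O[C@@]6(C)[C@H]([C@H]35)[C@]2(C)C1
F8 | step 22 | 13-membered ene-dione thioester | C[C@@H]1C[C@H](C)[C@H]2[C@H]3Oc4ccc(cc4)CC(=O)C=C(C(=O)SC(C)(C)C)C(=O)[C@H]5[C@H](C)[C@H]6O[C@@]6(C)[C@H]([C@H]35)[C@]2(C)C1
F9 | step 17 | methyl 2-hydroxy-core-dodecahydrofluorene-1-carboxylate | COC(=O)C1C(O)[C@H]2O[C@@]2(C)[C@@H]3[C@@H]1[C@H](Oc5ccc(C[C@H](O[Si](C)(C)C(C)(C)C)CCl)cc5)[C@@H]4[C@@H](C)C[C@@H](C)C[C@@]34C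
F10 | step 17 | methyl 2-(mesyloxy)-core-dodecahydrofluorene-1-carboxylate | COC(=O)C1C(OS(C)(=O)=O)[C@H]2O[C@@]2(C)[C@@H]3[C@@H]1[C@H](Oc5ccc(C[C@H](O[Si](C)(C)C(C)(C)C)CCl)cc5)[C@@H]4[C@@H](C)C[C@@H](C)C[C@@]34C
F11 | step 17 | methyl core-undecahydrofluorene-1-carboxylate (1,2-ene, C-2 unsubstituted) | COC(=O)C1=C[C@H]2O[C@@]2(C)[C@@H]3[C@@H]1[C@H](Oc5ccc(C[C@H](O[Si](C)(C)C(C)(C)C)CCl)cc5)[C@@H]4[C@@H](C)C[C@@H](C)C[C@@]34C
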